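**Retrosynthetic overview**
- Both threo 1-aryl-2-aryloxypropan-1-ol chains are cut at the aryl ether C–O bond (phenoxide SN2 on an α-mesyloxy ketone, inversion) and at the carbinol C–H (Felkin–Anh hydride reduction). They are attached one after the other to a tetrahydrofuran bis-phenol whose phenols are distinguished as a TIPS and a benzyl ether.
- The antipodal (R)- and (S)-mesyloxy ketones both come from one lipase kinetic resolution of racemic 2-hydroxy-1-(3,4-dimethoxyphenyl)propan-1-one, made from 3,4-dimethoxypropiophenone.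
- Tetrahydrofuran core: reductive deoxygenation of the hemiketal formed from the aryl A lithium reagent and a 3,4-trans-4,5-cis γ-lactone (sets C2).
- Lactone: α-methylation (C3), oxidative lactonisation, hydroboration, and a chiral phosphoric acid-catalysed (Z)-crotylboration of O-TIPS-vanillin (C4 and C5, the first stereocentres).
- Ring order: the γ-lactone is formed first and is then converted into the tetrahydrofuran ring; all benzene rings are bought.

Assumption (reading of the SMILES): the ring is (2S,3S,4S,5R), i.e. 2,3-trans-3,4-trans-4,5-cis; aryl A on C2 carries the (1R,2R)-threo chain and aryl B on C5 carries the (1S,2S)-threo chain.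

**Step 1**
Reactants: 1 vanillin (4-hydroxy-3-methoxybenzaldehyde)
Product: 2 3-methoxy-4-[(triisopropylsilyl)oxy]benzaldehyde
Conditions: TIPSCl (1.2 equiv), imidazole (2.5 equiv), DMF, rt
Reagents that add atoms: triisopropylsilyl chloride, CC(C)[Si](Cl)(C(C)C)C(C)C
Why: Imidazole-promoted O-silylation of the phenol; the bulky aryl silyl ether survives the later base, organolithium and Lewis acid steps and is a weaker donor than an alkyl ether, which disfavours later ionisation at the benzylic carbon para to it.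

**Step 2**
Reactants: 2 3-methoxy-4-[(triisopropylsilyl)oxy]benzaldehyde; 3 (Z)-crotylboronic acid pinacol ester
Product: 5 (1R,2S)-1-{3-methoxy-4-[(triisopropylsilyl)oxy]phenyl}-2-methylbut-3-en-1-ol, via pinacol borate ester 4 (not isolated)
Conditions: (R)-TRIP [(R)-3,3'-bis(2,4,6-triisopropylphenyl)-1,1'-binaphthyl-2,2'-diyl hydrogen phosphate, 5 mol %], toluene, −30 → 0 °C; aqueous work-up
Reagents that add atoms: none
Why: Chiral phosphoric acid-catalysed asymmetric crotylboration through a closed chair transition state, in which the (R)-acid directs attack to the re face of the aldehyde (1R) and the Z-crotyl geometry gives the syn methyl (2S), so the first two stereocentres are set by the catalyst.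

**Step 3**
Reactants: 5 (1R,2S)-1-{3-methoxy-4-[(triisopropylsilyl)oxy]phenyl}-2-methylbut-3-en-1-ol
Product: 7 (1R,2S)-1-{3-methoxy-4-[(triisopropylsilyl)oxy]phenyl}-2-methylbutane-1,4-diol, via bis(9-BBN) adduct 6 (not isolated)
Conditions: 9-BBN (2.2 equiv), THF, 0 °C → rt; then NaBO3·4H2O, THF/H2O, rt
Reagents that add atoms: sodium perborate tetrahydrate (supplies the new hydroxyl oxygen; drawn as the peroxoborate dimer without crystal water), O[B-]1(O)OO[B-](O)(O)OO1.[Na+].[Na+]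
Why: Anti-Markovnikov hydroboration of the terminal alkene followed by mild perborate oxidation, which spares the aryl silyl ether and touches no stereocentre.

**Step 4**
Reactants: 7 (1R,2S)-1-{3-methoxy-4-[(triisopropylsilyl)oxy]phenyl}-2-methylbutane-1,4-diol
Product: 9 (4S,5R)-5-{3-methoxy-4-[(triisopropylsilyl)oxy]phenyl}-4-methyldihydrofuran-2(3H)-one, via lactol 8 (not isolated)
Conditions: TEMPO (0.2 equiv), PhI(OAc)2 (2.5 equiv), CH2Cl2, rt
Reagents that add atoms: none
Why: TEMPO/PhI(OAc)2 oxidative lactonisation: the primary alcohol is oxidised selectively, the aldehyde is trapped by the benzylic hydroxyl as the lactol, and this is oxidised on to the γ-lactone with aryl and methyl cis.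

**Step 5**
Reactants: 9 (4S,5R)-5-{3-methoxy-4-[(triisopropylsilyl)oxy]phenyl}-4-methyldihydrofuran-2(3H)-one
Product: 11 (3S,4S,5R)-5-{3-methoxy-4-[(triisopropylsilyl)oxy]phenyl}-3,4-dimethyldihydrofuran-2(3H)-one, via lithium enolate 10 (not isolated)
Conditions: LiN(i-Pr)2 (1.1 equiv), THF, −78 °C; MeI (3 equiv), −78 → −40 °C
Reagents that add atoms: iodomethane, CI
Why: Kinetic lactone enolate alkylation in which MeI approaches the face opposite the cis-disposed C4 methyl and C5 aryl, giving the 3,4-trans methyl (3S).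

**Step 6**
Reactants: 11 (3S,4S,5R)-5-{3-methoxy-4-[(triisopropylsilyl)oxy]phenyl}-3,4-dimethyldihydrofuran-2(3H)-one; 12 1-(benzyloxy)-4-bromo-2-methoxybenzene
Product: 15 (3S,4S,5R)-2-[4-(benzyloxy)-3-methoxyphenyl]-5-{3-methoxy-4-[(triisopropylsilyl)oxy]phenyl}-3,4-dimethyltetrahydrofuran-2-ol (hemiketal; used crude), via aryllithium 13 (not isolated), via lithium hemiketal alkoxide 14 (not isolated)
Conditions: 12 (1.5 equiv), n-BuLi (1.45 equiv), THF, −78 °C, 30 min; add 11, −78 °C, 1 h; sat. aq NH4Cl at −78 °C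
Reagents that add atoms: none
Why: Bromine–lithium exchange and single addition of the aryllithium to the lactone carbonyl; the tetrahedral lithium alkoxide is stable at −78 °C, which prevents over-addition, and the buffered quench avoids epimerisation at C3.

**Step 7**
Reactants: 15 (3S,4S,5R)-2-[4-(benzyloxy)-3-methoxyphenyl]-5-{3-methoxy-4-[(triisopropylsilyl)oxy]phenyl}-3,4-dimethyltetrahydrofuran-2-ol
Product: 17 (2S,3S,4S,5R)-2-[4-(benzyloxy)-3-methoxyphenyl]-5-{3-methoxy-4-[(triisopropylsilyl)oxy]phenyl}-3,4-dimethyltetrahydrofuran, via oxocarbenium ion 16 (not isolated)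
Conditions: BF3·OEt2 (3 equiv), Et3SiH (5 equiv), CH2Cl2, −78 °C, 1 h; cold aqueous work-up
Reagents that add atoms: none
Why: Lewis acid-promoted reductive deoxygenation of the cyclic hemiketal: hydride adds to the inside face of the oxocarbenium envelope that has both methyls pseudo-equatorial, which is the face opposite the C5 aryl and C4 methyl, so the new aryl ends up trans to the C3 methyl (2S), and −78 °C keeps the cis C5 centre from epimerising.

**Step 8**
Reactants: 17 (2S,3S,4S,5R)-2-[4-(benzyloxy)-3-methoxyphenyl]-5-{3-methoxy-4-[(triisopropylsilyl)oxy]phenyl}-3,4-dimethyltetrahydrofuran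
Product: 18 4-{(2R,3S,4S,5S)-5-[4-(benzyloxy)-3-methoxyphenyl]-3,4-dimethyltetrahydrofuran-2-yl}-2-methoxyphenol
Conditions: n-Bu4NF (1.1 equiv), AcOH (1.1 equiv), THF, 0 °C
Reagents that add atoms: none
Why: Fluoride-induced cleavage of the aryl silyl ether (Si–F bond formation) frees only the aryl B phenol; the benzyl ether is untouched.

**Step 9**
Reactants: 19 1-(3,4-dimethoxyphenyl)propan-1-one
Product: 20 rac-2-bromo-1-(3,4-dimethoxyphenyl)propan-1-one
Conditions: CuBr2 (2.1 equiv), EtOAc/CHCl3 1:1, reflux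
Reagents that add atoms: copper dibromide, Br[Cu]Br
Why: CuBr2 α-bromination of the aryl ketone through its enol, selective for the α-carbon over the electron-rich ring.

**Step 10**
Reactants: 20 rac-2-bromo-1-(3,4-dimethoxyphenyl)propan-1-one
Product: 22 rac-1-(3,4-dimethoxyphenyl)-2-hydroxypropan-1-one, via formate ester 21 (not isolated)
Conditions: HCO2Na (3 equiv), MeOH, reflux
Reagents that add atoms: sodium formate (supplies the hydroxyl oxygen), [Na+].[O-]C=O
Why: SN2 displacement of the carbonyl-activated bromide by formate followed by methanolysis of the formate ester in the same flask gives the racemic α-hydroxy ketone.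

**Step 11**
Reactants: 22 rac-1-(3,4-dimethoxyphenyl)-2-hydroxypropan-1-one
Product: 23 (R)-1-(3,4-dimethoxyphenyl)-1-oxopropan-2-yl acetate; 24 (S)-1-(3,4-dimethoxyphenyl)-2-hydroxypropan-1-one (recovered unreacted enantiomer)
Conditions: lipase (immobilised Burkholderia cepacia lipase), vinyl acetate (3 equiv), MTBE, 30 °C, to about 52% conversion; chromatography
Reagents that add atoms: vinyl acetate, C=COC(C)=O
Why: Lipase-catalysed kinetic resolution by irreversible transesterification: the enzyme acylates only the (R)-alcohol (aroyl as large and methyl as medium substituent), so one operation delivers both antipodes needed for the two side chains.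

**Step 12**
Reactants: 23 (R)-1-(3,4-dimethoxyphenyl)-1-oxopropan-2-yl acetate
Product: 25 (R)-1-(3,4-dimethoxyphenyl)-2-hydroxypropan-1-one
Conditions: lipase (same enzyme), 0.1 M phosphate buffer pH 7/MTBE, 30 °C, stopped at about 90% conversion
Reagents that add atoms: none
Why: Lipase-catalysed hydrolysis of the enzyme's preferred (R)-acetate at neutral pH frees the ketol without base, so no racemisation or ketol shift occurs, and raises its ee a second time.

**Step 13**
Reactants: 25 (R)-1-(3,4-dimethoxyphenyl)-2-hydroxypropan-1-one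
Product: 26 (R)-1-(3,4-dimethoxyphenyl)-1-oxopropan-2-yl methanesulfonate
Conditions: MsCl (1.2 equiv), Et3N (1.5 equiv), CH2Cl2, −20 → 0 °C; used at once
Reagents that add atoms: methanesulfonyl chloride, CS(=O)(=O)Cl
Why: O-sulfonylation leaves the C–O bond and the stereocentre untouched and creates a carbonyl-activated leaving group.

**Step 14**
Reactants: 24 (S)-1-(3,4-dimethoxyphenyl)-2-hydroxypropan-1-one
Product: 27 (S)-1-(3,4-dimethoxyphenyl)-1-oxopropan-2-yl methanesulfonate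
Conditions: MsCl (1.2 equiv), Et3N (1.5 equiv), CH2Cl2, −20 → 0 °C; used at once
Reagents that add atoms: methanesulfonyl chloride, CS(=O)(=O)Cl
Why: O-sulfonylation with retention, as in step 13.

**Step 15**
Reactants: 18 4-{(2R,3S,4S,5S)-5-[4-(benzyloxy)-3-methoxyphenyl]-3,4-dimethyltetrahydrofuran-2-yl}-2-methoxyphenol; 26 (R)-1-(3,4-dimethoxyphenyl)-1-oxopropan-2-yl methanesulfonate
Product: 28 (S)-1-(3,4-dimethoxyphenyl)-2-(4-{(2R,3S,4S,5S)-5-[4-(benzyloxy)-3-methoxyphenyl]-3,4-dimethyltetrahydrofuran-2-yl}-2-methoxyphenoxy)propan-1-one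
Conditions: 26 (1.3 equiv), Cs2CO3 (1.5 equiv), MeCN, 0 °C → rt
Reagents that add atoms: none
Why: Williamson-type SN2 etherification in which the phenoxide displaces the carbonyl-activated secondary mesylate with inversion (R to S at the ether carbon), the mild carbonate base limiting epimerisation.

**Step 16**
Reactants: 28 (S)-1-(3,4-dimethoxyphenyl)-2-(4-{(2R,3S,4S,5S)-5-[4-(benzyloxy)-3-methoxyphenyl]-3,4-dimethyltetrahydrofuran-2-yl}-2-methoxyphenoxy)propan-1-one
Product: 29 (1S,2S)-1-(3,4-dimethoxyphenyl)-2-(4-{(2R,3S,4S,5S)-5-[4-(benzyloxy)-3-methoxyphenyl]-3,4-dimethyltetrahydrofuran-2-yl}-2-methoxyphenoxy)propan-1-ol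
Conditions: borohydride exchange resin (BH4− form of Amberlite IRA-400), MeOH/THF, 0 °C → rt
Reagents that add atoms: none
Why: Felkin–Anh (non-chelation) hydride reduction: the quaternary ammonium counter-ion cannot chelate, so hydride adds anti to the C–OAr bond and gives the threo (1S,2S) alcohol.

**Step 17**
Reactants: 29 (1S,2S)-1-(3,4-dimethoxyphenyl)-2-(4-{(2R,3S,4S,5S)-5-[4-(benzyloxy)-3-methoxyphenyl]-3,4-dimethyltetrahydrofuran-2-yl}-2-methoxyphenoxy)propan-1-ol
Product: 30 4-[(2S,3S,4S,5R)-5-(4-{[(1S,2S)-1-(3,4-dimethoxyphenyl)-1-hydroxypropan-2-yl]oxy}-3-methoxyphenyl)-3,4-dimethyltetrahydrofuran-2-yl]-2-methoxyphenol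
Conditions: H2 (1 atm), 10% Pd/C, EtOAc, rt, monitored
Reagents that add atoms: none
Why: Catalytic hydrogenolysis of the aryl benzyl ether in neutral EtOAc is much faster than cleavage of the secondary benzylic C–O bonds of the ring and the side chain.

**Step 18**
Reactants: 30 4-[(2S,3S,4S,5R)-5-(4-{[(1S,2S)-1-(3,4-dimethoxyphenyl)-1-hydroxypropan-2-yl]oxy}-3-methoxyphenyl)-3,4-dimethyltetrahydrofuran-2-yl]-2-methoxyphenol; 27 (S)-1-(3,4-dimethoxyphenyl)-1-oxopropan-2-yl methanesulfonate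
Product: 31 (R)-1-(3,4-dimethoxyphenyl)-2-{4-[(2S,3S,4S,5R)-5-(4-{[(1S,2S)-1-(3,4-dimethoxyphenyl)-1-hydroxypropan-2-yl]oxy}-3-methoxyphenyl)-3,4-dimethyltetrahydrofuran-2-yl]-2-methoxyphenoxy}propan-1-one
Conditions: 27 (1.3 equiv), Cs2CO3 (1.5 equiv), MeCN, 0 °C → rt
Reagents that add atoms: none
Why: SN2 etherification with inversion (S to R); the phenoxide reacts while the free secondary alcohol of the first chain is not deprotonated by carbonate.

**Step 19**
Reactants: 31 (R)-1-(3,4-dimethoxyphenyl)-2-{4-[(2S,3S,4S,5R)-5-(4-{[(1S,2S)-1-(3,4-dimethoxyphenyl)-1-hydroxypropan-2-yl]oxy}-3-methoxyphenyl)-3,4-dimethyltetrahydrofuran-2-yl]-2-methoxyphenoxy}propan-1-one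
Product: 32 (1R,2R)-1-(3,4-dimethoxyphenyl)-2-{4-[(2S,3S,4S,5R)-5-(4-{[(1S,2S)-1-(3,4-dimethoxyphenyl)-1-hydroxypropan-2-yl]oxy}-3-methoxyphenyl)-3,4-dimethyltetrahydrofuran-2-yl]-2-methoxyphenoxy}propan-1-ol (CNP0116650.17)
Conditions: borohydride exchange resin (BH4− form of Amberlite IRA-400), MeOH/THF, 0 °C → rt
Reagents that add atoms: none
Why: Felkin–Anh hydride reduction as in step 16, here giving the threo (1R,2R) alcohol from the (R)-ketone.

**Compound list**
1 | vanillin (4-hydroxy-3-methoxybenzaldehyde) | COc1cc(C=O)ccc1O | starting material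
2 | 3-methoxy-4-[(triisopropylsilyl)oxy]benzaldehyde | COc1cc(C=O)ccc1O[Si](C(C)C)(C(C)C)C(C)C | intermediate
3 | (Z)-crotylboronic acid pinacol ester | C/C=C\CB1OC(C)(C)C(C)(C)O1 | starting material
4 | pinacol borate ester of alcohol 5 | C=C[C@H](C)[C@@H](OB1OC(C)(C)C(C)(C)O1)c1ccc(O[Si](C(C)C)(C(C)C)C(C)C)c(OC)c1 | intermediate (not isolated)
5 | (1R,2S)-1-{3-methoxy-4-[(triisopropylsilyl)oxy]phenyl}-2-methylbut-3-en-1-ol | C=C[C@H](C)[C@@H](O)c1ccc(O[Si](C(C)C)(C(C)C)C(C)C)c(OC)c1 | intermediate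
6 | bis(9-BBN) adduct of 5 (B-alkyl at C4, O-boryl at C1) | C1CCC2CCCC1B2CC[C@H](C)[C@@H](OB1C2CCCC1CCC2)c1ccc(O[Si](C(C)C)(C(C)C)C(C)C)c(OC)c1 | intermediate (not isolated)
7 | (1R,2S)-1-{3-methoxy-4-[(triisopropylsilyl)oxy]phenyl}-2-methylbutane-1,4-diol | OCC[C@H](C)[C@@H](O)c1ccc(O[Si](C(C)C)(C(C)C)C(C)C)c(OC)c1 | intermediate
8 | (4S,5R)-5-{3-methoxy-4-[(triisopropylsilyl)oxy]phenyl}-4-methyltetrahydrofuran-2-ol (lactol, both anomers) | OC1C[C@H](C)[C@H](c2ccc(O[Si](C(C)C)(C(C)C)C(C)C)c(OC)c2)O1 | intermediate (not isolated)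
9 | (4S,5R)-5-{3-methoxy-4-[(triisopropylsilyl)oxy]phenyl}-4-methyldihydrofuran-2(3H)-one | O=C1C[C@H](C)[C@H](c2ccc(O[Si](C(C)C)(C(C)C)C(C)C)c(OC)c2)O1 | intermediate
10 | lithium enolate of lactone 9 | [Li]OC1=C[C@H](C)[C@H](c2ccc(O[Si](C(C)C)(C(C)C)C(C)C)c(OC)c2)O1 | intermediate (not isolated)
11 | (3S,4S,5R)-5-{3-methoxy-4-[(triisopropylsilyl)oxy]phenyl}-3,4-dimethyldihydrofuran-2(3H)-one | O=C1[C@@H](C)[C@H](C)[C@H](c2ccc(O[Si](C(C)C)(C(C)C)C(C)C)c(OC)c2)O1 | intermediate
12 | 1-(benzyloxy)-4-bromo-2-methoxybenzene | COc1cc(Br)ccc1OCc1ccccc1 | starting material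
13 | [4-(benzyloxy)-3-methoxyphenyl]lithium | [Li]c1ccc(OCc2ccccc2)c(OC)c1 | intermediate (not isolated)
14 | lithium alkoxide of hemiketal 15 | COc1cc(C2(O[Li])O[C@@H](c3ccc(O[Si](C(C)C)(C(C)C)C(C)C)c(OC)c3)[C@@H](C)[C@@H]2C)ccc1OCc1ccccc1 | intermediate (not isolated)
15 | (3S,4S,5R)-2-[4-(benzyloxy)-3-methoxyphenyl]-5-{3-methoxy-4-[(triisopropylsilyl)oxy]phenyl}-3,4-dimethyltetrahydrofuran-2-ol (C2 anomers, in equilibrium with the open hydroxy ketone) | COc1cc(C2(O)O[C@@H](c3ccc(O[Si](C(C)C)(C(C)C)C(C)C)c(OC)c3)[C@@H](C)[C@@H]2C)ccc1OCc1ccccc1 | intermediate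
16 | cyclic oxocarbenium ion from 15 (hydroxytrifluoroborate salt) | COc1cc(C2=[O+][C@@H](c3ccc(O[Si](C(C)C)(C(C)C)C(C)C)c(OC)c3)[C@@H](C)[C@@H]2C)ccc1OCc1ccccc1.O[B-](F)(F)F | intermediate (not isolated)
17 | (2S,3S,4S,5R)-2-[4-(benzyloxy)-3-methoxyphenyl]-5-{3-methoxy-4-[(triisopropylsilyl)oxy]phenyl}-3,4-dimethyltetrahydrofuran | COc1cc([C@H]2O[C@@H](c3ccc(O[Si](C(C)C)(C(C)C)C(C)C)c(OC)c3)[C@@H](C)[C@@H]2C)ccc1OCc1ccccc1 | intermediate
18 | 4-{(2R,3S,4S,5S)-5-[4-(benzyloxy)-3-methoxyphenyl]-3,4-dimethyltetrahydrofuran-2-yl}-2-methoxyphenol | COc1cc([C@H]2O[C@@H](c3ccc(O)c(OC)c3)[C@@H](C)[C@@H]2C)ccc1OCc1ccccc1 | intermediate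
19 | 1-(3,4-dimethoxyphenyl)propan-1-one | CCC(=O)c1ccc(OC)c(OC)c1 | starting material
20 | rac-2-bromo-1-(3,4-dimethoxyphenyl)propan-1-one | CC(Br)C(=O)c1ccc(OC)c(OC)c1 | intermediate
21 | rac-1-(3,4-dimethoxyphenyl)-1-oxopropan-2-yl formate | CC(OC=O)C(=O)c1ccc(OC)c(OC)c1 | intermediate (not isolated)
22 | rac-1-(3,4-dimethoxyphenyl)-2-hydroxypropan-1-one | CC(O)C(=O)c1ccc(OC)c(OC)c1 | intermediate
23 | (R)-1-(3,4-dimethoxyphenyl)-1-oxopropan-2-yl acetate | C[C@@H](OC(C)=O)C(=O)c1ccc(OC)c(OC)c1 | intermediate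
24 | (S)-1-(3,4-dimethoxyphenyl)-2-hydroxypropan-1-one | C[C@H](O)C(=O)c1ccc(OC)c(OC)c1 | intermediate
25 | (R)-1-(3,4-dimethoxyphenyl)-2-hydroxypropan-1-one | C[C@@H](O)C(=O)c1ccc(OC)c(OC)c1 | intermediate
26 | (R)-1-(3,4-dimethoxyphenyl)-1-oxopropan-2-yl methanesulfonate | C[C@@H](OS(C)(=O)=O)C(=O)c1ccc(OC)c(OC)c1 | intermediate
27 | (S)-1-(3,4-dimethoxyphenyl)-1-oxopropan-2-yl methanesulfonate | C[C@H](OS(C)(=O)=O)C(=O)c1ccc(OC)c(OC)c1 | intermediate
28 | (S)-1-(3,4-dimethoxyphenyl)-2-(4-{(2R,3S,4S,5S)-5-[4-(benzyloxy)-3-methoxyphenyl]-3,4-dimethyltetrahydrofuran-2-yl}-2-methoxyphenoxy)propan-1-one | COc1cc([C@H]2O[C@@H](c3ccc(O[C@@H](C)C(=O)c4ccc(OC)c(OC)c4)c(OC)c3)[C@@H](C)[C@@H]2C)ccc1OCc1ccccc1 | intermediate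
29 | (1S,2S)-1-(3,4-dimethoxyphenyl)-2-(4-{(2R,3S,4S,5S)-5-[4-(benzyloxy)-3-methoxyphenyl]-3,4-dimethyltetrahydrofuran-2-yl}-2-methoxyphenoxy)propan-1-ol | COc1cc([C@H]2O[C@@H](c3ccc(O[C@@H](C)[C@@H](O)c4ccc(OC)c(OC)c4)c(OC)c3)[C@@H](C)[C@@H]2C)ccc1OCc1ccccc1 | intermediate
30 | 4-[(2S,3S,4S,5R)-5-(4-{[(1S,2S)-1-(3,4-dimethoxyphenyl)-1-hydroxypropan-2-yl]oxy}-3-methoxyphenyl)-3,4-dimethyltetrahydrofuran-2-yl]-2-methoxyphenol | COc1cc([C@H]2O[C@@H](c3ccc(O[C@@H](C)[C@@H](O)c4ccc(OC)c(OC)c4)c(OC)c3)[C@@H](C)[C@@H]2C)ccc1O | intermediate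
31 | (R)-1-(3,4-dimethoxyphenyl)-2-{4-[(2S,3S,4S,5R)-5-(4-{[(1S,2S)-1-(3,4-dimethoxyphenyl)-1-hydroxypropan-2-yl]oxy}-3-methoxyphenyl)-3,4-dimethyltetrahydrofuran-2-yl]-2-methoxyphenoxy}propan-1-one | COc1ccc(C(=O)[C@@H](C)Oc2ccc([C@H]3O[C@@H](c4ccc(O[C@@H](C)[C@@H](O)c5ccc(OC)c(OC)c5)c(OC)c4)[C@@H](C)[C@@H]3C)cc2OC)cc1OC | intermediate
32 | (1R,2R)-1-(3,4-dimethoxyphenyl)-2-{4-[(2S,3S,4S,5R)-5-(4-{[(1S,2S)-1-(3,4-dimethoxyphenyl)-1-hydroxypropan-2-yl]oxy}-3-methoxyphenyl)-3,4-dimethyltetrahydrofuran-2-yl]-2-methoxyphenoxy}propan-1-ol | COc1ccc([C@@H](O)[C@@H](C)Oc2ccc([C@H]3O[C@@H](c4ccc(O[C@@H](C)[C@@H](O)c5ccc(OC)c(OC)c5)c(OC)c4)[C@@H](C)[C@@H]3C)cc2OC)cc1OC | target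

**Totals and risks**
Total step count: 19. Longest linear sequence: 13 steps (steps 1–8 and 15–19, from vanillin).

The three steps most likely to fail:

Step 7. The facial selectivity of hydride delivery at C2 may be incomplete, and BF3·OEt2 can epimerise the cis benzylic C5 centre if the mixture warms. The fallback sets out from lactone 11 and comes back at 17; it closes the ring by an SN1 cycloetherification at C2, in which the C5–O bond is never broken. Lactone 11 is opened with Me(MeO)NH·HCl/AlMe3 (CH2Cl2, 0 °C) to the γ-hydroxy Weinreb amide F1. This is silylated at once (Et3SiCl, imidazole, DMF) to the triethylsilyl ether F2. Aryllithium 13 (THF, −78 °C) converts F2 into the aryl ketone F3, and NaBH4 (MeOH, 0 °C) reduces this to the benzylic alcohol F4, of which both C1 epimers are used. MsCl/Et3N (CH2Cl2, −20 °C) gives the benzylic mesylate F5, which ionises to the p-benzyloxybenzyl cation. The silyl ether oxygen captures the cation on the face away from the neighbouring methyl, and loss of the silyl group closes the ring to 17.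

Step 15 (the same applies to step 18). The α-aryloxy ketone or the mesylate may epimerise under carbonate, or the mesylate may eliminate. The fallback sets out from phenol 18 and the free (R)-ketol 25 and comes back at 28. It is a base-free Mitsunobu etherification (PPh3, DIAD, toluene, 0 °C → rt), which also inverts the carbinol carbon and skips mesylate 26; it makes no new compound (F0). For step 18 the same is done with 30 and (S)-ketol 24 to reach 31.

Step 19 (the same applies to step 16). The substrate-controlled threo:erythro ratio may be too low. The fallback sets out from ketone 31 and comes back at 32. It is a catalyst-controlled asymmetric transfer hydrogenation with RuCl[(S,S)-TsDPEN](p-cymene) in HCO2H/Et3N 5:2 at rt; the catalyst's preference for the (1R)-carbinol reinforces the Felkin preference. It makes no new compound (F0). For step 16 the (R,R)-catalyst is used on 28 to reach 29.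

**Further compounds**
F1 | step 7 | (2S,3S,4R)-4-hydroxy-N-methoxy-4-{3-methoxy-4-[(triisopropylsilyl)oxy]phenyl}-N,2,3-trimethylbutanamide | CON(C)C(=O)[C@@H](C)[C@H](C)[C@@H](O)c1ccc(O[Si](C(C)C)(C(C)C)C(C)C)c(OC)c1
F2 | step 7 | (2S,3S,4R)-N-methoxy-4-{3-methoxy-4-[(triisopropylsilyl)oxy]phenyl}-N,2,3-trimethyl-4-[(triethylsilyl)oxy]butanamide | CON(C)C(=O)[C@@H](C)[C@H](C)[C@@H](O[Si](CC)(CC)CC)c1ccc(O[Si](C(C)C)(C(C)C)C(C)C)c(OC)c1
F3 | step 7 | (2S,3S,4R)-1-[4-(benzyloxy)-3-methoxyphenyl]-4-{3-methoxy-4-[(triisopropylsilyl)oxy]phenyl}-2,3-dimethyl-4-[(triethylsilyl)oxy]butan-1-one | COc1cc(C(=O)[C@@H](C)[C@H](C)[C@@H](O[Si](CC)(CC)CC)c2ccc(O[Si](C(C)C)(C(C)C)C(C)C)c(OC)c2)ccc1OCc1ccccc1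
F4 | step 7 | (2S,3S,4R)-1-[4-(benzyloxy)-3-methoxyphenyl]-4-{3-methoxy-4-[(triisopropylsilyl)oxy]phenyl}-2,3-dimethyl-4-[(triethylsilyl)oxy]butan-1-ol (C1 epimers) | COc1cc(C(O)[C@@H](C)[C@H](C)[C@@H](O[Si](CC)(CC)CC)c2ccc(O[Si](C(C)C)(C(C)C)C(C)C)c(OC)c2)ccc1OCc1ccccc1
F5 | step 7 | C1 methanesulfonate of F4 (formed and consumed in the flask) | COc1cc(C(OS(C)(=O)=O)[C@@H](C)[C@H](C)[C@@H](O[Si](CC)(CC)CC)c2ccc(O[Si](C(C)C)(C(C)C)C(C)C)c(OC)c2)ccc1OCc1ccccc1
F0 | step 15 | none | none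
F0 | step 19 | none | none
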